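**Retrosynthetic overview**
1. The target is a constitutional isomer of 4-henicosylpyridine 1-oxide. Disconnect the pyrrole N1–C2 bond and the aldehyde C=O together. In the forward ring contraction, O moves onto pyridine C2 (new C–O bond) and N moves from C2 to C3 (new C–N bond).
2. 4-Henicosylpyridine 1-oxide comes from 4-henicosylpyridine by peracid N-oxidation.
3. 4-Henicosylpyridine comes from 4-methylpyridine and 1-bromoicosane by lateral alkylation (C1 + C20 = C21 chain).
4. Ring order: the pyridine ring is bought. The pyrrole is the only ring made, and it is formed last, out of the pyridine ring itself.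

Assumption: the SMILES is read as 3-henicosyl-1H-pyrrole-2-carbaldehyde (C26H47NO; unbranched C21 chain at C3, CHO at C2, free N–H). It has no stereocentre, so there is no enantiomer to control.

**Step 1**
Reactants: 1 4-methylpyridine; 2 1-bromoicosane
Product: 4 4-henicosylpyridine, via (pyridin-4-ylmethyl)lithium 3 (not isolated)
Conditions: 1 (1.2 equiv), LDA (commercial solution, 1.15 equiv), THF, −78 °C, 45 min; then 2 (1.0 equiv) in THF, −78 °C → rt, 12 h
Reagents that add atoms: none
Why: Lateral lithiation of 4-picoline (LDA deprotonates the aza-benzylic methyl group without adding to the ring) followed by SN2 alkylation with an unhindered primary bromide builds the C21 chain, the slight excess of 1 suppresses double alkylation, and no stereocentre is formed.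

**Step 2**
Reactants: 4 4-henicosylpyridine
Product: 5 4-henicosylpyridine 1-oxide
Conditions: mCPBA (1.2 equiv), CH2Cl2, 0 °C → rt, 3 h; plug of basic Al2O3 (CH2Cl2 → 5% MeOH/CH2Cl2)
Reagents that add atoms: mCPBA (3-chloroperoxybenzoic acid), O=C(OO)c1cccc(Cl)c1
Why: Peracid N-oxidation of a pyridine (electrophilic oxygen transfer to the nitrogen lone pair) leaves the saturated chain untouched, the basic alumina plug removes all acid that would divert the next step, and no stereocentre is formed.

**Step 3**
Reactants: 5 4-henicosylpyridine 1-oxide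
Product: 9 3-henicosyl-1H-pyrrole-2-carbaldehyde, via oxaziridine valence isomer 6 (not isolated), via 5-henicosyl-1,2-oxazepine 7 (not isolated), via 3-henicosyl-2H-pyrrole-2-carbaldehyde 8 (not isolated)
Conditions: hν (254 nm, low-pressure Hg lamp, FEP flow coil, about 15 min residence), Cu(O3SOC12H25)2 (50 mol%), NaO3SOC12H25 (40 mM), Ar-sparged H2O/t-BuOH 19:1, 2 mM in 5, 45 °C; run to about 85% conversion
Reagents that add atoms: none
Why: Proposed new method: a metallomicellar copper-relay photochemical ring contraction, in which the amphiphilic N-oxide 5 is co-assembled into anionic dodecyl sulfate micelles whose surface gathers divalent copper ions by ion exchange next to the hydrated N-oxide head group, so that hydrogen bonding blue-shifts the π,π* band of 5 to about 255 nm where product 9 (maximum near 290 nm) absorbs weakly, the picosecond singlet state (too short-lived for diffusional quenching by copper) closes O onto C2 (new C–O bond) to give oxaziridine 6, which opens electrocyclically to 1,2-oxazepine 7, interfacial divalent copper binds 7 and triggers N–O scission to a copper-held iminyl/dienolate (acylvinylnitrene-like) species that closes N onto the former C3 (new C–N bond) to give 2H-pyrrole 8, and 8 tautomerises irreversibly to aromatic 9, with the C2/C6 symmetry of 5 allowing only the 3-alkyl-2-formyl isomer and no stereocentre surviving; the closest known reaction types are the UV photoisomerisation of small water-soluble pyridine N-oxides to 2-formylpyrroles in homogeneous aqueous copper salt solution and Lewis-acid–surfactant-combined catalysis of ground-state reactions in water, which have never been joined or applied to a water-insoluble lipid-chain N-oxide.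

**Compound list**
1 | 4-methylpyridine (4-picoline) | Cc1ccncc1 | starting material
2 | 1-bromoicosane | CCCCCCCCCCCCCCCCCCCCBr | starting material
3 | (pyridin-4-ylmethyl)lithium | [Li]Cc1ccncc1 | intermediate (not isolated)
4 | 4-henicosylpyridine | CCCCCCCCCCCCCCCCCCCCCc1ccncc1 | intermediate
5 | 4-henicosylpyridine 1-oxide | CCCCCCCCCCCCCCCCCCCCCc1cc[n+]([O-])cc1 | intermediate
6 | 4-henicosyl-7-oxa-1-azabicyclo[4.1.0]hepta-2,4-diene (racemic transient) | CCCCCCCCCCCCCCCCCCCCCC1=CC2ON2C=C1 | intermediate (not isolated)
7 | 5-henicosyl-1,2-oxazepine | CCCCCCCCCCCCCCCCCCCCCC1=CC=NOC=C1 | intermediate (not isolated)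
8 | 3-henicosyl-2H-pyrrole-2-carbaldehyde (racemic transient) | CCCCCCCCCCCCCCCCCCCCCC1=CC=NC1C=O | intermediate (not isolated)
9 | 3-henicosyl-1H-pyrrole-2-carbaldehyde | CCCCCCCCCCCCCCCCCCCCCc1cc[nH]c1C=O | target

**Total step count:** 3. **Longest linear sequence:** 3.

**Steps most likely to fail**

**Step 3 (the proposed new step).**
- Risks: photodeoxygenation back to 4, oxygen walk to a 3-hydroxypyridine, secondary photolysis of 9, static quenching of copper-bound 5, and incomplete solubilisation of the C21 amphiphile.
- A realistic aim is 35–50% yield, with recovered 4 and 5 recycled.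
- Fallback (known chemistry only): it sets out from 1-bromoicosane 2 and comes back at target 9. Mg turnings in THF convert 2 into icosylmagnesium bromide F1. This adds at 0 °C to purchased 1-(benzenesulfonyl)-1H-pyrrole-3-carbaldehyde (O=Cc1ccn(S(=O)(=O)c2ccccc2)c1) to give racemic 1-[1-(benzenesulfonyl)-1H-pyrrol-3-yl]henicosan-1-ol F2. Ionic hydrogenation (Et3SiH, CF3CO2H, CH2Cl2, 0 °C) gives 1-(benzenesulfonyl)-3-henicosyl-1H-pyrrole F3. NaOH in MeOH/THF at reflux frees 3-henicosyl-1H-pyrrole F4. Vilsmeier–Haack formylation (POCl3, DMF, 1,2-dichloroethane) attacks mainly C2 next to the alkyl group and gives [(3-henicosyl-1H-pyrrol-2-yl)methylidene]dimethylazanium chloride F5. Aqueous NaOH hydrolyses this salt to 9. The minor regioisomer 4-henicosyl-1H-pyrrole-2-carbaldehyde F6 (about one part in four) is removed by chromatography.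

**Step 1.**
- Risks: the waxy bromide is poorly soluble at low temperature, so the SN2 step is slow, and some double alkylation or proton transfer can occur.
- Fallback: it sets out from 4-methylpyridine 1 (through its lithio derivative 3) and comes back at 4-henicosylpyridine 4. Two equivalents of 3 are acylated in a Claisen-type reaction by purchased methyl icosanoate to give 1-(pyridin-4-yl)henicosan-2-one F7. Huang-Minlon Wolff–Kishner reduction (N2H4·H2O, KOH, diethylene glycol, 130 → 200 °C) proceeds through 1-(pyridin-4-yl)henicosan-2-one hydrazone F8 and removes the carbonyl oxygen to give 4.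

**Step 2.**
- Risks: the oxidation itself is safe. The surfactant-like product emulsifies on aqueous washing, and residual carboxylic acid would spoil step 3.
- Fallback: it sets out from 1-bromoicosane 2 and comes back at N-oxide 5. The N–O bond is brought in with a purchased building block, so no oxidation is needed. PPh3 in refluxing MeCN converts 2 into icosyl(triphenyl)phosphonium bromide F9. NaN(SiMe3)2 in THF gives the ylide icosylidene(triphenyl)phosphorane F10. Wittig olefination of purchased pyridine-4-carbaldehyde 1-oxide gives (Z)-4-(henicos-1-en-1-yl)pyridine 1-oxide F11. Diimide (TsNHNH2, NaOAc, aqueous THF, reflux) saturates the C=C bond without touching the N–O bond and gives 5.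

**Further compounds**
F1 | step 3 | icosylmagnesium bromide | CCCCCCCCCCCCCCCCCCCC[Mg]Br
F2 | step 3 | 1-[1-(benzenesulfonyl)-1H-pyrrol-3-yl]henicosan-1-ol (racemic) | CCCCCCCCCCCCCCCCCCCCC(O)c1ccn(S(=O)(=O)c2ccccc2)c1
F3 | step 3 | 1-(benzenesulfonyl)-3-henicosyl-1H-pyrrole | CCCCCCCCCCCCCCCCCCCCCc1ccn(S(=O)(=O)c2ccccc2)c1
F4 | step 3 | 3-henicosyl-1H-pyrrole | CCCCCCCCCCCCCCCCCCCCCc1cc[nH]c1
F5 | step 3 | [(3-henicosyl-1H-pyrrol-2-yl)methylidene]dimethylazanium chloride | CCCCCCCCCCCCCCCCCCCCCc1cc[nH]c1C=[N+](C)C.[Cl-]
F6 | step 3 | 4-henicosyl-1H-pyrrole-2-carbaldehyde (minor regioisomer, removed) | CCCCCCCCCCCCCCCCCCCCCc1c[nH]c(C=O)c1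
F7 | step 1 | 1-(pyridin-4-yl)henicosan-2-one | CCCCCCCCCCCCCCCCCCCC(=O)Cc1ccncc1
F8 | step 1 | 1-(pyridin-4-yl)henicosan-2-one hydrazone | CCCCCCCCCCCCCCCCCCCC(=NN)Cc1ccncc1
F9 | step 2 | icosyl(triphenyl)phosphonium bromide | CCCCCCCCCCCCCCCCCCCC[P+](c1ccccc1)(c1ccccc1)c1ccccc1.[Br-]
F10 | step 2 | icosylidene(triphenyl)phosphorane | CCCCCCCCCCCCCCCCCCCC=P(c1ccccc1)(c1ccccc1)c1ccccc1
F11 | step 2 | (Z)-4-(henicos-1-en-1-yl)pyridine 1-oxide | CCCCCCCCCCCCCCCCCCC/C=C\c1cc[n+]([O-])cc1
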